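**Retrosynthetic overview**

- Feature used: on each aromatic ring the C8 ketone carbon is ortho to the free C7 hydroxyl (O7–C7–C8–C=O, a salicyl-type chelate), and its (R) α-carbon carries a methyl and a two-carbon arm, which is the branched adduct of a formyl C–H bond to a C4 diene.
- The two ethyl groups are vinyl groups before the last step; both C(=O)–Cα bonds and both stereocentres come from a double enantioselective hydroacylation of buta-1,3-diene by the bridged bis(8-formylchroman).
- The dialdehyde is cut at the C6–CH–C6' methine into two molecules of 5,7-dihydroxy-2,2-dimethylchroman-8-carbaldehyde and 6-methylheptanal; C6 is the only free ring carbon, so the bridge can only form there.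
- The chroman aldehyde comes from 2,4,6-trihydroxybenzaldehyde; O4 is benzylated first so that prenylation and cyclisation with 2-methylbut-3-en-2-ol can only close the pyran onto the hydroxyl beside the formyl group (O1 next to C8).
- Ring order: the benzene ring is bought, the dihydropyran ring of each chroman is closed in step 2, and no ring is formed after that.

Key step: step 5

Remark: the sense of induction of a chiral bisphosphine in this diene hydroacylation cannot be predicted; the ligand is DTBM-SEGPHOS, and the enantiomer that gives the (R) ketone is to be fixed in a trial on the monomeric 8-formylchroman.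

Step 1
Reactants: 1 2,4,6-trihydroxybenzaldehyde; 2 benzyl bromide
Product: 3 4-(benzyloxy)-2,6-dihydroxybenzaldehyde
Conditions: BnBr (1.0 equiv), NaHCO3 (1.2 equiv), DMF, 25–40 °C
Reagents that add atoms: benzyl bromide (2), BrCc1ccccc1
Why: Williamson etherification should go at the para hydroxyl, the most acidic one and the only one that cannot hydrogen-bond to the formyl oxygen, so a weak base and one equivalent of halide should stop at the mono-ether, with any 2,4-dibenzyl ether removed by chromatography.

Step 2
Reactants: 3 4-(benzyloxy)-2,6-dihydroxybenzaldehyde; 4 2-methylbut-3-en-2-ol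
Product: 6 5-(benzyloxy)-7-hydroxy-2,2-dimethylchroman-8-carbaldehyde, via C-prenyl phenol 5 (not isolated)
Conditions: 4 (1.2 equiv), BF3·OEt2 (0.3 equiv), 1,4-dioxane, 25 °C; then p-TsOH·H2O (0.1 equiv), 70 °C
Reagents that add atoms: 2-methylbut-3-en-2-ol (4), C=CC(C)(C)O
Why: Friedel–Crafts prenylation by the dimethylallyl cation at C3 (equivalent to C5) is followed by acid-catalysed Markovnikov hydroalkoxylation of the prenyl alkene, and because O4 is blocked the only hydroxyl next to the prenyl group is the one ortho to the formyl group, which places the pyran oxygen beside the aldehyde carbon without regiochemical ambiguity.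

Step 3
Reactants: 6 5-(benzyloxy)-7-hydroxy-2,2-dimethylchroman-8-carbaldehyde
Product: 7 5,7-dihydroxy-2,2-dimethylchroman-8-carbaldehyde
Conditions: H2 (1 atm), 10% Pd/C, EtOAc, 25 °C
Reagents that add atoms: none
Why: Hydrogenolysis of the benzyl aryl ether is fast under neutral conditions, while the aldehyde, deactivated by three ring oxygens and chelated to O7–H, should survive if the uptake is stopped after one equivalent.

Step 4
Reactants: 7 5,7-dihydroxy-2,2-dimethylchroman-8-carbaldehyde (two molecules); 8 6-methylheptanal
Product: 11 6,6'-(6-methylheptane-1,1-diyl)bis(5,7-dihydroxy-2,2-dimethylchroman-8-carbaldehyde), via benzylic carbinol 9 (not isolated), via ortho-quinone methide 10 (not isolated)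
Conditions: 7 (2.1 equiv), 8 (1.0 equiv, slow addition), p-TsOH·H2O (0.1 equiv), AcOH, 60 °C
Reagents that add atoms: 6-methylheptanal (8), CC(C)CCCCC=O
Why: In this Baeyer-type phenol–aldehyde condensation, as used for bridged acylphloroglucinol dimers, the ring is hydroxyalkylated at C6, its only unsubstituted carbon, water is lost to the ortho-quinone methide, and a second molecule adds through its own C6, the hydrogen-bonded aryl aldehydes being far poorer electrophiles than the aliphatic one.

Step 5
Reactants: 11 6,6'-(6-methylheptane-1,1-diyl)bis(5,7-dihydroxy-2,2-dimethylchroman-8-carbaldehyde); 12 buta-1,3-diene (two molecules)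
Product: 14 6,6'-(6-methylheptane-1,1-diyl)bis{5,7-dihydroxy-2,2-dimethyl-8-[(2R)-2-methylbut-3-enoyl]chroman}, via mono-ketone mono-aldehyde 13 (not isolated)
Conditions: [Rh(cod)Cl]2 (5 mol%), DTBM-SEGPHOS (11 mol%, whichever enantiomer leads to the (R) ketone), K3PO4 (10 mol%), buta-1,3-diene (10 equiv), toluene/THF, sealed tube, 40 °C
Reagents that add atoms: buta-1,3-diene (12), C=CC=C
Why: Proposed new method: after deprotonation of the C7 hydroxyl, monovalent rhodium binds the phenoxide and adds oxidatively into the adjacent C8 formyl C–H bond to give a five-membered trivalent acyl rhodium hydride chelate (Rh–O–C7–C8–C=O) that resists decarbonylation; hydride transfer to coordinated butadiene gives a 1-methylallyl ligand, and C–C reductive elimination at its methyl-bearing terminus forms the C(=O)–CH(CH3)CH=CH2 bond, first at one aldehyde (13) and then at the other. The closest known reaction types are rhodium-catalysed intermolecular hydroacylation of alkenes and alkynes by salicylaldehydes under phenoxide chelation, also in enantioselective form with chiral phosphines, and ruthenium- or cobalt-catalysed hydroacylation of dienes to β,γ-unsaturated ketones; a branched, enantioselective addition to a conjugated diene inside the salicyl chelate, used twice on one substrate, is not established. No ring is closed. Each new α-stereocentre is set by the chiral bisphosphine, which selects the face of the equilibrating methylallyl terminus in the reductive elimination; the two sites react independently, so a wrong event ends mainly in a separable (R,S) diastereomer and the (R,R) product is enriched. The step needs branched over linear regioselectivity, expected from bond formation at the substituted allyl terminus inside the rigid O,C-chelate as in rhodium allyl chemistry, C–H over phenol O–H addition, secured by the chelate, and survival of the unconjugated alkene and the α-centre, for which only catalytic weak base and 40 °C are used.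

Step 6
Reactants: 14 6,6'-(6-methylheptane-1,1-diyl)bis{5,7-dihydroxy-2,2-dimethyl-8-[(2R)-2-methylbut-3-enoyl]chroman}
Product: 16 6,6'-(6-methylheptane-1,1-diyl)bis{5,7-dihydroxy-2,2-dimethyl-8-[(2R)-2-methylbutanoyl]chroman} (CNP0324275.1), via half-reduced ketone 15 (not isolated)
Conditions: H2 (1 atm), RhCl(PPh3)3 (5 mol%), toluene/EtOH 1:1, 25 °C
Reagents that add atoms: none
Why: Homogeneous hydrogenation with chlorotris(triphenylphosphine)rhodium saturates monosubstituted alkenes under neutral conditions without the double-bond migration typical of palladium on carbon, so the vinyl groups should become ethyl groups while the aryl ketones and the (R) α-centres, whose spatial arrangement and CIP descriptor are unchanged, stay intact.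

**Compound list**

1 | 2,4,6-trihydroxybenzaldehyde | O=Cc1c(O)cc(O)cc1O | starting material
2 | benzyl bromide | BrCc1ccccc1 | starting material
3 | 4-(benzyloxy)-2,6-dihydroxybenzaldehyde | O=Cc1c(O)cc(OCc2ccccc2)cc1O | intermediate
4 | 2-methylbut-3-en-2-ol | C=CC(C)(C)O | starting material
5 | 4-(benzyloxy)-2,6-dihydroxy-3-(3-methylbut-2-en-1-yl)benzaldehyde | O=Cc1c(O)cc(OCc2ccccc2)c(CC=C(C)C)c1O | intermediate (not isolated)
6 | 5-(benzyloxy)-7-hydroxy-2,2-dimethylchroman-8-carbaldehyde | O=Cc1c(O)cc(OCc2ccccc2)c2c1OC(C)(C)CC2 | intermediate
7 | 5,7-dihydroxy-2,2-dimethylchroman-8-carbaldehyde | O=Cc1c(O)cc(O)c2c1OC(C)(C)CC2 | intermediate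
8 | 6-methylheptanal | CC(C)CCCCC=O | starting material
9 | 5,7-dihydroxy-6-(1-hydroxy-6-methylheptyl)-2,2-dimethylchroman-8-carbaldehyde (racemic carbinol) | CC(C)CCCCC(O)c1c(O)c(C=O)c2c(c1O)CCC(C)(C)O2 | intermediate (not isolated)
10 | 5-hydroxy-2,2-dimethyl-6-(6-methylheptylidene)-7-oxo-3,4,6,7-tetrahydro-2H-chromene-8-carbaldehyde (ortho-quinone methide, one tautomer, alkene geometry open) | CC(C)CCCCC=C1C(=O)C(C=O)=C2OC(C)(C)CCC2=C1O | intermediate (not isolated)
11 | 6,6'-(6-methylheptane-1,1-diyl)bis(5,7-dihydroxy-2,2-dimethylchroman-8-carbaldehyde) | CC(C)CCCCC(c1c(O)c2c(c(C=O)c1O)OC(C)(C)CC2)c1c(O)c2c(c(C=O)c1O)OC(C)(C)CC2 | intermediate (key-step precursor)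
12 | buta-1,3-diene | C=CC=C | starting material
13 | 6-[1-(8-formyl-5,7-dihydroxy-2,2-dimethylchroman-6-yl)-6-methylheptyl]-5,7-dihydroxy-2,2-dimethyl-8-[(2R)-2-methylbut-3-enoyl]chroman (both epimers at the bridging carbon, which converge) | CC(C)CCCCC(c1c(O)c2c(c(C(=O)[C@H](C)C=C)c1O)OC(C)(C)CC2)c1c(O)c2c(c(C=O)c1O)OC(C)(C)CC2 | intermediate (not isolated)
14 | 6,6'-(6-methylheptane-1,1-diyl)bis{5,7-dihydroxy-2,2-dimethyl-8-[(2R)-2-methylbut-3-enoyl]chroman} | CC(C)CCCCC(c1c(O)c2c(c(C(=O)[C@H](C)C=C)c1O)OC(C)(C)CC2)c1c(O)c2c(c(C(=O)[C@H](C)C=C)c1O)OC(C)(C)CC2 | intermediate (key-step product)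
15 | analogue of 14 with one (2R)-2-methylbutanoyl and one (2R)-2-methylbut-3-enoyl arm (both epimers at the bridging carbon) | CC(C)CCCCC(c1c(O)c2c(c(C(=O)[C@H](C)CC)c1O)OC(C)(C)CC2)c1c(O)c2c(c(C(=O)[C@H](C)C=C)c1O)OC(C)(C)CC2 | intermediate (not isolated)
16 | 6,6'-(6-methylheptane-1,1-diyl)bis{5,7-dihydroxy-2,2-dimethyl-8-[(2R)-2-methylbutanoyl]chroman} | CC[C@@H](C)C(=O)c1c(O)c(C(CCCCC(C)C)c2c(O)c3c(c(C(=O)[C@H](C)CC)c2O)OC(C)(C)CC3)c(O)c2c1OC(C)(C)CC2 | target

Total step count: 6
Longest linear sequence: 6 steps (1 → 3 → 6 → 7 → 11 → 14 → 16)

**Steps most likely to fail**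

Step 5 (carries the new method). The acyl rhodium hydride may not turn over with the diene, bond formation may occur at the unsubstituted allyl terminus or with poor facial discrimination, and the β,γ-alkene may migrate into conjugation and then close onto O7. The fallback uses known chemistry, sets out from 11 and comes back at 16. All four phenols of 11 are capped with MOMCl and NaH in DMF to give the tetrakis(methoxymethyl) dialdehyde F1. Brown crotylboration of both aldehydes with (E)-crotyldiisopinocampheylborane made from (−)-α-pinene (THF/Et2O, −78 °C, then NaOH/H2O2) should give the anti bis(homoallylic alcohol) F2 with each methyl-bearing carbon (R). The carbinol centres are destroyed later, and if the sense at the methyl carbon proves opposite the reagent from (+)-α-pinene is used. Diimide reduction of the two vinyl groups (2-nitrobenzenesulfonylhydrazide, Et3N, CH2Cl2) gives the bis(sec-butyl carbinol) F3, Dess–Martin oxidation gives the tetra-MOM diketone F4, and HCl in MeOH/THF at 25 °C removes the MOM groups to give 16.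

Step 4. The ortho-quinone methide may tautomerise to the styrene or oligomerise faster than the second, formyl-deactivated arene adds, and the aliphatic aldehyde may self-condense under acid. The fallback sets out from 7 and 8 and comes back at 11. Three-component condensation of 7, 8 and sodium p-toluenesulfinate in aqueous formic acid at 25 °C should give the isolable 5,7-dihydroxy-2,2-dimethyl-6-[6-methyl-1-(p-tolylsulfonyl)heptyl]chroman-8-carbaldehyde F5. Treating F5 with a second equivalent of 7 and K2CO3 in MeCN at 25 °C releases the quinone methide 10 slowly, and it is captured at C6 of the phenoxide of 7 by conjugate addition to give 11.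

Step 2. Friedel–Crafts prenylation of the formyl-deactivated ring may stall, over-alkylate at the second free position, or be accompanied by acid-induced benzyl migration. The fallback sets out from 4, replaces steps 1 to 3 and comes back at 7. Phloroglucinol F6 (purchased) and 4 with BF3·OEt2 in dioxane give the symmetrical 5,7-dihydroxy-2,2-dimethylchroman F7. Vilsmeier–Haack formylation (POCl3, DMF, 0 °C, aqueous hydrolysis) followed by chromatographic separation from the 6-formyl regioisomer then gives 7. Here the formyl group enters after the pyran ring instead of directing its closure, at the price of a regioisomer separation.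

Further compounds
F1 | step 5 | 6,6'-(6-methylheptane-1,1-diyl)bis[5,7-bis(methoxymethoxy)-2,2-dimethylchroman-8-carbaldehyde] | CC(C)CCCCC(c1c(OCOC)c2c(c(C=O)c1OCOC)OC(C)(C)CC2)c1c(OCOC)c2c(c(C=O)c1OCOC)OC(C)(C)CC2
F2 | step 5 | tetra-MOM bis[(1R,2R)-1-hydroxy-2-methylbut-3-enyl] compound (anti homoallylic alcohols at both C8 positions) | CC(C)CCCCC(c1c(OCOC)c2c(c([C@H](O)[C@H](C)C=C)c1OCOC)OC(C)(C)CC2)c1c(OCOC)c2c(c([C@H](O)[C@H](C)C=C)c1OCOC)OC(C)(C)CC2
F3 | step 5 | tetra-MOM bis[(1R,2R)-1-hydroxy-2-methylbutyl] compound | CC(C)CCCCC(c1c(OCOC)c2c(c([C@H](O)[C@H](C)CC)c1OCOC)OC(C)(C)CC2)c1c(OCOC)c2c(c([C@H](O)[C@H](C)CC)c1OCOC)OC(C)(C)CC2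
F4 | step 5 | tetrakis(methoxymethyl) ether of 16 | CC(C)CCCCC(c1c(OCOC)c2c(c(C(=O)[C@H](C)CC)c1OCOC)OC(C)(C)CC2)c1c(OCOC)c2c(c(C(=O)[C@H](C)CC)c1OCOC)OC(C)(C)CC2
F5 | step 4 | 5,7-dihydroxy-2,2-dimethyl-6-[6-methyl-1-(p-tolylsulfonyl)heptyl]chroman-8-carbaldehyde (racemic) | CC(C)CCCCC(c1c(O)c(C=O)c2OC(C)(C)CCc2c1O)S(=O)(=O)c1ccc(C)cc1
F6 | step 2 | phloroglucinol (purchased starting material of the fallback) | Oc1cc(O)cc(O)c1
F7 | step 2 | 5,7-dihydroxy-2,2-dimethylchroman | CC1(C)CCc2c(O)cc(O)cc2O1
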